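The plan:
1. Retrosynthetic cuts, in order: the angelate C–O bond. Then the lactone C–O bond together with C2–C3 of the cyclopentane (aldehyde plus an ester-bearing allyl metal). Then the C9–O and C8–H bonds, back to a cyclohex-2-enone. Finally C5–C6 and C9–C10 of the six-membered ring (retro-Diels–Alder).
2. Enabling feature: in the carbocycle C5–C10 the spiro carbon C5 and the CH(CH3) carbon C10 are neighbours. C6(CH2O)=C7–C8(OH) is a reduced enone, that is, the dehydrogenated form of a C7=C8 silyl enol ether. C6–C7–C8–C9 is therefore a 2-silyloxydiene, and C5–C10 is the α,β-bond of an (E)-2-substituted but-2-enal whose formyl carbon (C4) and α-arm (C1) are the two cyclopentane CH2 groups.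
3. Forward order: the cyclohexene first (step 6), then its oxidation pattern (steps 7–12), then cyclopentane and lactone in one operation (step 17), and the angelate last.
4. Stereochemistry: C5/C10 are absolute from a chiral oxazaborolidinium catalyst and relative from the E-enal. C9 comes from enolate hydroxylation anti to the C10 methyl group, and C8 from axial hydride delivery. C2/C3 come from a closed allylchromium transition state on a conformationally locked ring. The Z-alkene of the ester comes from angelic acid.

Key step: step 6

Locants and faces: from compound 13 on, the spiro[4.5]decane locants of the target are used. C1H2, C2H (acrylate carbon), C3H–O and C4H2 are the cyclopentane atoms. C5 is the spiro carbon, C6 bears CH2O, C7 to C9 follow, and C10 bears CH3. With the six-membered ring drawn flat and C5, C6, C7, C8, C9, C10 running clockwise, β is toward the viewer and α is away. PMB = 4-methoxybenzyl, TBS = tert-butyldimethylsilyl, TIPDS = 1,1,3,3-tetraisopropyldisiloxane-1,3-diyl.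

Assumption: the sense of induction in step 6 is read from the usual binding model of this catalyst class (formyl C–H···O contact, s-trans enal), which calls for the catalyst derived from (R)-α,α-diphenylprolinol. Should the adduct prove antipodal, the equally available (S)-catalyst would be used and nothing else would change.

Step 1
Reactants: 1 pent-4-enal
Product: 2 N-tert-butyl imine of pent-4-enal
Conditions: t-BuNH2, 4 Å MS, Et2O, 0 °C → rt
Reagents that add atoms: tert-butylamine, CC(C)(C)N
Why: Condensation of an unhindered aldehyde with a primary amine under water removal gives the aldimine, which masks the formyl group and makes its α-carbon the only site that the base of step 2 can metalate (first half of a directed aldol condensation).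

Step 2
Reactants: 2 N-tert-butyl imine of pent-4-enal; 3 acetaldehyde
Product: 6 (E)-2-ethylidenepent-4-enal, via lithiated imine 4 (not isolated), via hydroxy imine 5 (not isolated)
Conditions: LiN(iPr)2, THF, −78 → 0 °C; 3, −78 °C; then aq. oxalic acid, hexane, rt → reflux
Reagents that add atoms: water, O (formyl oxygen of 6); LiN(iPr)2, [Li+].CC(C)[N-]C(C)C (lithium only in 4)
Why: Directed aldol condensation through a metalloenamine: the preformed lithium azaenolate 4 adds to acetaldehyde without self-condensation of either aldehyde, and acidic hydrolysis of 5 with loss of water gives the conjugated enal as the E isomer, in which the β-methyl group avoids the formyl group.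

Step 3
Reactants: 7 4-methoxybenzyl alcohol; 8 allyl bromide
Product: 9 allyl 4-methoxybenzyl ether
Conditions: NaH, Bu4NI (cat.), THF, 0 °C → rt
Reagents that add atoms: none
Why: Williamson ether synthesis of a primary alkoxide with a reactive allylic bromide.

Step 4
Reactants: 9 allyl 4-methoxybenzyl ether; 10 methyl vinyl ketone
Product: 11 (E)-5-(4-methoxybenzyloxy)pent-3-en-2-one
Conditions: second-generation Hoveyda–Grubbs catalyst (cat.), excess 10, CH2Cl2, 40 °C
Reagents that add atoms: none
Why: Olefin cross metathesis between an electron-neutral terminal alkene and an electron-poor enone, a pairing that disfavours homodimers and gives the conjugated E-enone under thermodynamic control.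

Step 5
Reactants: 11 (E)-5-(4-methoxybenzyloxy)pent-3-en-2-one
Product: 12 (E)-2-(tert-butyldimethylsilyloxy)-5-(4-methoxybenzyloxy)penta-1,3-diene
Conditions: TBSOTf, Et3N, Et2O, 0 °C
Reagents that add atoms: TBSOTf, CC(C)(C)[Si](C)(C)OS(=O)(=O)C(F)(F)F
Why: Soft enolisation: O-silylation of the enone followed by removal of a proton from the methyl group by Et3N gives the cross-conjugated 2-silyloxydiene, the E-alkene being untouched and the less accessible γ-CH2O protons being left alone.

Step 6
Reactants: 6 (E)-2-ethylidenepent-4-enal; 12 (E)-2-(tert-butyldimethylsilyloxy)-5-(4-methoxybenzyloxy)penta-1,3-diene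
Product: 13 cyclohexene silyl enol ether aldehyde (5β-CHO 5α-allyl 6β-CH2OPMB 10α-CH3)
Conditions: (R)-1-(2-methylphenyl)-3,3-diphenyltetrahydro-1H,3H-pyrrolo[1,2-c][1,3,2]oxazaborole (20 mol %) + Tf2NH (18 mol %), CH2Cl2, −78 → −20 °C
Reagents that add atoms: none
Why: The boron of the protonated oxazaborolidine binds the formyl oxygen of 6 (anti to the substituted α-carbon, supported by a formyl C–H···O contact), which lowers the LUMO of the s-trans enal, and 12 adds in a concerted, asynchronous, suprafacial [4+2] cycloaddition in which C9–C10 runs ahead of C5–C6. The closest known reaction type is the oxazaborolidinium-catalysed Diels–Alder reaction of 2-substituted and 2,3-disubstituted enals with 2-silyloxybuta-1,3-dienes. The only ring formed, the cyclohexene C5–C10, closes by this intermolecular six-centre cycloaddition and keeps its C7=C8 double bond as a regiodefined silyl enol ether. C5 and C10: their relative configuration (methyl cis to allyl) is carried over stereospecifically from the E-alkene of 6, and their absolute configuration is set by the catalyst, one phenyl group of which covers the C2-Re face of the bound enal so that the diene reaches the C2-Si face. C6: a formyl-endo approach puts CH2OPMB cis to CHO as drawn, but this centre becomes sp2 in step 7, so the endo/exo outcome has no consequence. The step needs regiocontrol and cycloaddition in preference to open-chain Mukaiyama-type addition: the 2-silyloxy group makes the CH2 terminus of 12 its most nucleophilic site (bond to the enal β-carbon), the 4-alkyl group reinforces the same orientation, and the low temperature and the non-nucleophilic Tf2N counter-ion keep the silyl group on oxygen until both bonds are made.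

Step 7
Reactants: 13 cyclohexene silyl enol ether aldehyde
Product: 16 enone aldehyde (C6=C7 8-oxo), via 7α-phenylselanyl ketone 14 (not isolated), via selenoxide 15 (not isolated)
Conditions: PhSeCl, CH2Cl2, −78 °C; then 30% H2O2, pyridine, 0 °C → rt
Reagents that add atoms: PhSeCl, Cl[Se]c1ccccc1 (selenium only in 14 and 15); hydrogen peroxide, OO (oxygen only in 15)
Why: Selenenylation of a silyl enol ether followed by selenoxide syn-elimination: PhSeCl attacks the nucleophilic C7 far faster than the isolated allyl alkene and from the face opposite to the C6 side chain, which puts selenium cis to H-6, the only β-hydrogen, so that oxidation delivers the C6=C7 enone regiospecifically (erasing the C6 centre), a selenium-based dehydrogenation being chosen over one with palladium diacetate because divalent palladium could engage the allyl arm in cycloalkenylation.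

Step 8
Reactants: 16 enone aldehyde; 17 (methoxymethyl)triphenylphosphonium chloride
Product: 19 methyl enol ether enone, via methoxymethylidene ylide 18 (not isolated)
Conditions: 17, KN(SiMe3)2, THF, 0 °C; then 16, −78 → 0 °C
Reagents that add atoms: none
Why: Wittig methoxymethylenation: the non-stabilised ylide 18 reacts at low temperature with the non-enolisable aldehyde much faster than with the conjugated ketone, adding the carbon that becomes C3, and the E/Z mixture of enol ethers (E drawn) is of no consequence because both isomers converge in step 9.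

Step 9
Reactants: 19 methyl enol ether enone
Product: 20 dimethyl acetal enone
Conditions: PPTS (cat.), MeOH, rt
Reagents that add atoms: methanol, CO
Why: Acid-catalysed addition of methanol to the enol ether through its oxocarbenium ion gives one dimethyl acetal from both isomers, a mask for the C3 aldehyde that withstands the basic, reducing and oxidising steps 10–15.

Step 10
Reactants: 20 dimethyl acetal enone
Product: 22 9β-hydroxy enone, via sodium dienolate 21 (not isolated)
Conditions: NaN(SiMe3)2, THF, −78 °C; 2-(benzenesulfonyl)-3-phenyloxaziridine, −78 °C; AcOH quench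
Reagents that add atoms: 2-(benzenesulfonyl)-3-phenyloxaziridine, O=S(=O)(c1ccccc1)N1OC1c1ccccc1; NaN(SiMe3)2, [Na+].C[Si](C)(C)[N-][Si](C)(C)C (sodium only in 21)
Why: Electrophilic hydroxylation of a kinetic enolate with an N-sulfonyloxaziridine: the hindered amide base removes an α′-proton at C9 rather than a γ-proton, and the oxidant approaches the cross-conjugated dienolate 21 anti to the adjacent 10α-methyl group, giving the 9β-alcohol, which is also the more stable (equatorial) epimer of this epimerisable centre.

Step 11
Reactants: 22 9β-hydroxy enone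
Product: 23 8α,9β-diol
Conditions: NaBH4, CeCl3·7H2O, MeOH, −78 °C
Reagents that add atoms: none
Why: Luche reduction: the cerium-modified borohydride adds 1,2 only, and hydride enters axially from the β face of the conformer with equatorial 9β-OH and 10α-CH3 groups, giving the pseudoequatorial 8α-alcohol trans to the 9β-hydroxyl.

Step 12
Reactants: 23 8α,9β-diol
Product: 24 TIPDS-bridged allyl acetal
Conditions: (iPr2SiCl)2O, imidazole, DMF, rt
Reagents that add atoms: 1,3-dichloro-1,1,3,3-tetraisopropyldisiloxane, CC(C)[Si](Cl)(C(C)C)O[Si](Cl)(C(C)C)C(C)C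
Why: Bridging silylation of a trans-diequatorial 1,2-diol with the bifunctional dichlorodisiloxane gives a seven-membered ring that protects both alcohols in one step and locks the half-chair in which 10-CH3 is equatorial and the C1 arm pseudoaxial.

Step 13
Reactants: 24 TIPDS-bridged allyl acetal
Product: 26 C2 aldehyde (5α-CH2CHO), via terminal diol 25 (not isolated)
Conditions: OsO4 (cat.), NaIO4, 2,6-lutidine, dioxane/H2O, rt
Reagents that add atoms: OsO4, O=[Os](=O)(=O)=O; NaIO4, [Na+].[O-]I(=O)(=O)=O; water, O
Why: Lemieux–Johnson cleavage: OsO4 dihydroxylates the monosubstituted allyl alkene much faster than the hindered C6=C7 bond with its quaternary and two oxygenated allylic neighbours, periodate cleaves 25, and because the C2 aldehyde is released oxidatively at buffered pH no free hydroxyl on this arm ever meets the masked C3 aldehyde, with which it would close a six-membered cyclic acetal.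

Step 14
Reactants: 26 C2 aldehyde; 27 methyl acrylate
Product: 28 Morita–Baylis–Hillman alcohol
Conditions: excess 27, DABCO, MeOH, rt
Reagents that add atoms: none
Why: Morita–Baylis–Hillman reaction: the DABCO–acrylate zwitterion adds to the unhindered formyl group, whose neopentyl-type α-carbon suppresses self-aldolisation, and the new carbinol centre (both epimers) is destroyed in step 15.

Step 15
Reactants: 28 Morita–Baylis–Hillman alcohol
Product: 29 (Z)-allylic bromide acetal
Conditions: NBS, Me2S, CH2Cl2, 0 °C → rt
Reagents that add atoms: N-bromosuccinimide, O=C1CCC(=O)N1Br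
Why: Allylic bromination with transposition: the hydroxyl is activated by the bromosulfonium reagent and displaced by bromide in an SN2′ sense at the terminal methylene, giving the conjugated trisubstituted ester with the usual Z geometry (chain cis to CH2Br, vinylic hydrogen cis to the ester).

Step 16
Reactants: 29 (Z)-allylic bromide acetal
Product: 30 (Z)-allylic bromide aldehyde
Conditions: Amberlyst-15, acetone/H2O, rt
Reagents that add atoms: water, O
Why: Acid-catalysed hydrolysis of an unhindered dimethyl acetal on a sulfonic acid resin in wet acetone, conditions under which the disiloxane bridge, the PMB ether and the primary allylic bromide persist.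

Step 17
Reactants: 30 (Z)-allylic bromide aldehyde
Product: 33 PMB-protected spiro lactone, via allylchromium species 31 (not isolated), via cis-hydroxy ester 32 (not isolated)
Conditions: CrCl2 (excess), THF, high dilution, rt; aqueous work-up; PPTS (cat.), CH2Cl2, rt
Reagents that add atoms: CrCl2, Cl[Cr]Cl (chromium only in 31)
Why: Intramolecular Barbier-type Nozaki–Hiyama allylation followed by lactonisation: divalent chromium reduces only the allylic bromide, the ester-bearing Z-allylchromium 31 adds through its γ-carbon C2 to the tethered aldehyde carbon C3 (5-exo-trig) in a closed chair-like transition state that places acrylate and alkoxide cis on the new five-membered ring, the only arrangement that can lactonise, and the TIPDS-locked half-chair, in which the pseudoaxial C1 arm is flanked on the C10 side by the methyl group but on the C6 side only by a flat sp2 carbon, should steer both new substituents to the C6 face as in the target.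

Step 18
Reactants: 33 PMB-protected spiro lactone
Product: 34 primary allylic alcohol
Conditions: DDQ, CH2Cl2/pH 7 buffer, 0 °C
Reagents that add atoms: none
Why: Oxidative cleavage of the electron-rich PMB ether by DDQ through hydride abstraction and hydrolysis of the oxocarbenium ion, with the silyl ethers and the electron-poor methylene lactone inert and a limited amount of oxidant at 0 °C sparing the liberated allylic alcohol.

Step 19
Reactants: 34 primary allylic alcohol; 35 angelic acid
Product: 37 TIPDS-protected angelate, via mixed anhydride 36 (not isolated)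
Conditions: 35, 2,4,6-trichlorobenzoyl chloride, Et3N, toluene, rt; then 34, toluene, 80 °C
Reagents that add atoms: 2,4,6-trichlorobenzoyl chloride, O=C(Cl)c1c(Cl)cc(Cl)cc1Cl (aroyl group only in 36)
Why: Yamaguchi-type esterification through the preformed mixed anhydride 36 without a nucleophilic catalyst: the primary alcohol attacks the less hindered angeloyl carbonyl, and the absence of an addition–elimination catalyst keeps the Z-alkene from isomerising to the tiglate.

Step 20
Reactants: 37 TIPDS-protected angelate
Product: 38 target CNP0224912.1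
Conditions: HF·pyridine, pyridine/THF, 0 °C → rt
Reagents that add atoms: none
Why: Fluoride-induced cleavage of both Si–O bonds of the disiloxane bridge under mildly acidic HF·pyridine conditions, which avoid the basic media that would endanger the angelate and the methylene lactone, acyl migration being excluded because the ester-bearing CH2 is trans to C8 across C6=C7.

Compound list
1 | pent-4-enal | C=CCCC=O | starting material
2 | (E)-N-tert-butylpent-4-en-1-imine | C=CCC/C=N/C(C)(C)C | intermediate
3 | acetaldehyde | CC=O | starting material
4 | lithium azaenolate of 2 (N-lithio N-tert-butylpenta-1,4-dienylamine) | [Li]N(C=CCC=C)C(C)(C)C | intermediate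
5 | 3-[(tert-butylimino)methyl]hex-5-en-2-ol (both diastereomers) | CC(O)C(CC=C)C=NC(C)(C)C | intermediate
6 | (E)-2-ethylidenepent-4-enal (methyl cis to allyl, trans to CHO) | C/C=C(/C=O)CC=C | intermediate
7 | 4-methoxybenzyl alcohol | COc1ccc(CO)cc1 | starting material
8 | allyl bromide | C=CCBr | starting material
9 | allyl 4-methoxybenzyl ether | C=CCOCc1ccc(OC)cc1 | intermediate
10 | but-3-en-2-one (methyl vinyl ketone) | C=CC(C)=O | starting material
11 | (E)-5-(4-methoxybenzyloxy)pent-3-en-2-one | CC(=O)/C=C/COCc1ccc(OC)cc1 | intermediate
12 | (E)-2-(tert-butyldimethylsilyloxy)-5-(4-methoxybenzyloxy)penta-1,3-diene | C=C(O[Si](C)(C)C(C)(C)C)/C=C/COCc1ccc(OC)cc1 | intermediate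
13 | (1R,2S,6S)-1-allyl-4-(tert-butyldimethylsilyloxy)-2-[(4-methoxybenzyloxy)methyl]-6-methylcyclohex-3-ene-1-carbaldehyde (5β-CHO, 5α-allyl, 6β-CH2OPMB, 10α-CH3, C7=C8 silyl enol ether) | O=C[C@@]1(CC=C)[C@@H](COCc2ccc(OC)cc2)C=C(O[Si](C)(C)C(C)(C)C)C[C@@H]1C | intermediate
14 | 7α-phenylselanyl 8-ketone from 13 (SePh and H-6 both α) | O=C[C@@]1(CC=C)[C@@H](COCc2ccc(OC)cc2)[C@H]([Se]c2ccccc2)C(=O)C[C@@H]1C | intermediate
15 | selenoxide of 14 | O=C[C@@]1(CC=C)[C@@H](COCc2ccc(OC)cc2)[C@H]([Se](=O)c2ccccc2)C(=O)C[C@@H]1C | intermediate
16 | (1R,6S)-1-allyl-2-[(4-methoxybenzyloxy)methyl]-6-methyl-4-oxocyclohex-2-ene-1-carbaldehyde (5β-CHO, 5α-allyl, C6=C7, 8-oxo, 10α-CH3) | O=C[C@@]1(CC=C)C(COCc2ccc(OC)cc2)=CC(=O)C[C@@H]1C | intermediate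
17 | (methoxymethyl)triphenylphosphonium chloride | COC[P+](c1ccccc1)(c1ccccc1)c1ccccc1.[Cl-] | starting material
18 | (methoxymethylidene)triphenylphosphorane | COC=P(c1ccccc1)(c1ccccc1)c1ccccc1 | intermediate
19 | 5α-allyl-5β-[(E)-2-methoxyethenyl]-6-(PMB-oxymethyl)-10α-methylcyclohex-6-en-8-one (E drawn, Z isomer also formed) | CO/C=C/[C@@]1(CC=C)C(COCc2ccc(OC)cc2)=CC(=O)C[C@@H]1C | intermediate
20 | 5α-allyl-5β-(2,2-dimethoxyethyl)-6-(PMB-oxymethyl)-10α-methylcyclohex-6-en-8-one | COC(OC)C[C@@]1(CC=C)C(COCc2ccc(OC)cc2)=CC(=O)C[C@@H]1C | intermediate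
21 | sodium C8=C9 dienolate of 20 | COC(OC)C[C@@]1(CC=C)C(COCc2ccc(OC)cc2)=CC([O-])=C[C@@H]1C.[Na+] | intermediate
22 | 9β-hydroxy derivative of 20 (OH trans to 10α-CH3) | COC(OC)C[C@@]1(CC=C)C(COCc2ccc(OC)cc2)=CC(=O)[C@@H](O)[C@@H]1C | intermediate
23 | 8α,9β-diol from 22 (C6=C7 retained) | COC(OC)C[C@@]1(CC=C)C(COCc2ccc(OC)cc2)=C[C@H](O)[C@@H](O)[C@@H]1C | intermediate
24 | 8α,9β-O-TIPDS derivative of 23 | COC(OC)C[C@@]1(CC=C)C(COCc3ccc(OC)cc3)=C[C@@H]2O[Si](C(C)C)(C(C)C)O[Si](C(C)C)(C(C)C)O[C@H]2[C@@H]1C | intermediate
25 | 24 with the allyl group dihydroxylated to CH2CH(OH)CH2OH (both epimers) | COC(OC)C[C@@]1(CC(O)CO)C(COCc3ccc(OC)cc3)=C[C@@H]2O[Si](C(C)C)(C(C)C)O[Si](C(C)C)(C(C)C)O[C@H]2[C@@H]1C | intermediate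
26 | 24 with 5α-CH2CHO in place of 5α-allyl | COC(OC)C[C@@]1(CC=O)C(COCc3ccc(OC)cc3)=C[C@@H]2O[Si](C(C)C)(C(C)C)O[Si](C(C)C)(C(C)C)O[C@H]2[C@@H]1C | intermediate
27 | methyl acrylate | C=CC(=O)OC | starting material
28 | 5α-[2-hydroxy-3-(methoxycarbonyl)but-3-enyl] compound (both carbinol epimers), otherwise as 26 | COC(OC)C[C@@]1(CC(O)C(=C)C(=O)OC)C(COCc3ccc(OC)cc3)=C[C@@H]2O[Si](C(C)C)(C(C)C)O[Si](C(C)C)(C(C)C)O[C@H]2[C@@H]1C | intermediate
29 | 5α-[(Z)-4-bromo-3-(methoxycarbonyl)but-2-enyl]-5β-(2,2-dimethoxyethyl) compound | COC(OC)C[C@@]1(C/C=C(\CBr)C(=O)OC)C(COCc3ccc(OC)cc3)=C[C@@H]2O[Si](C(C)C)(C(C)C)O[Si](C(C)C)(C(C)C)O[C@H]2[C@@H]1C | intermediate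
30 | 5α-[(Z)-4-bromo-3-(methoxycarbonyl)but-2-enyl]-5β-(2-oxoethyl) compound | O=CC[C@@]1(C/C=C(\CBr)C(=O)OC)C(COCc3ccc(OC)cc3)=C[C@@H]2O[Si](C(C)C)(C(C)C)O[Si](C(C)C)(C(C)C)O[C@H]2[C@@H]1C | intermediate
31 | allylchromium dichloride from 30 (CrCl2 in place of Br) | O=CC[C@@]1(C/C=C(\C[Cr](Cl)Cl)C(=O)OC)C(COCc3ccc(OC)cc3)=C[C@@H]2O[Si](C(C)C)(C(C)C)O[Si](C(C)C)(C(C)C)O[C@H]2[C@@H]1C | intermediate
32 | spiro[4.5]dec-6-ene with 3-OH and 2-[1-(methoxycarbonyl)ethenyl] cis to each other on the C6 face (H-2, H-3 toward C10) | C=C(C(=O)OC)[C@H]1C[C@]2(C[C@H]1O)C(COCc4ccc(OC)cc4)=C[C@@H]3O[Si](C(C)C)(C(C)C)O[Si](C(C)C)(C(C)C)O[C@H]3[C@@H]2C | intermediate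
33 | cis-fused α-methylene-γ-lactone from 32 (6-CH2OPMB, 8α,9β-O-TIPDS) | C=C1C(=O)O[C@@H]2C[C@@]3(C[C@H]12)C(COCc5ccc(OC)cc5)=C[C@@H]4O[Si](C(C)C)(C(C)C)O[Si](C(C)C)(C(C)C)O[C@H]4[C@@H]3C | intermediate
34 | 33 with 6-CH2OH | C=C1C(=O)O[C@@H]2C[C@@]3(C[C@H]12)C(CO)=C[C@@H]4O[Si](C(C)C)(C(C)C)O[Si](C(C)C)(C(C)C)O[C@H]4[C@@H]3C | intermediate
35 | angelic acid, (Z)-2-methylbut-2-enoic acid | C/C=C(/C)C(=O)O | starting material
36 | angelic 2,4,6-trichlorobenzoic anhydride | C/C=C(/C)C(=O)OC(=O)c1c(Cl)cc(Cl)cc1Cl | intermediate
37 | angelate of 34 | C=C1C(=O)O[C@@H]2C[C@@]3(C[C@H]12)C(COC(=O)/C(C)=C\C)=C[C@@H]4O[Si](C(C)C)(C(C)C)O[Si](C(C)C)(C(C)C)O[C@H]4[C@@H]3C | intermediate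
38 | CNP0224912.1, (2R,3R,5R,8S,9S,10R) in the locants used here | C=C1C(=O)O[C@@H]2C[C@@]3(C[C@H]12)C(COC(=O)/C(C)=C\C)=C[C@H](O)[C@@H](O)[C@@H]3C | target

Total step count: 20. Longest linear sequence: 18 steps (steps 3–20, from 4-methoxybenzyl alcohol 7).

Steps most likely to fail

Step 6. What may go wrong: bond formation between the fully substituted α-carbon of 6 and the substituted terminus of 12 may be slow at the temperatures at which the catalyst still tells the enal faces apart. Protodesilylation of the diene or open-chain Mukaiyama-type addition could then take over, or face selection could be incomplete. Fallback: the same two components 6 and 12 are combined without asymmetric catalysis, under Me2AlCl in CH2Cl2 or under high pressure, to give the racemic adduct. The antipodes are separated by preparative chromatography on a chiral stationary phase. Compound 13 re-enters the route at step 7 and the mirror-image adduct F1 is set aside. The cycloaddition, its regiochemistry and the methyl/allyl relationship stay as planned, and only the origin of the absolute configuration moves from catalysis to resolution.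

Step 17. What may go wrong: the two faces of the forming cyclopentane differ only through C6 and C10, so face selection by the substrate may be poor. Slow closure would also favour protonation or dimerisation of the allyl metal. Fallback: control is moved from the substrate to a chiral catalyst. Starting again from 30, a catalytic Nozaki–Hiyama allylation is run with CrCl2 (catalytic) and an enantiopure bis(oxazolinyl)carbazole or oxazoline–sulfonamide ligand chosen to match the required C3 configuration. Mn powder serves as terminal reductant and Me3SiCl as turnover reagent. This gives the trimethylsilyl ether of the cis-hydroxy ester F2, which PPTS in MeOH desilylates and lactonises, returning to 33.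

Step 14. What may go wrong: the amine-catalysed addition is slow and reversible, and it may stall while the acrylate is consumed by oligomerisation or by addition of methanol. Fallback: a stoichiometric aldol/elimination sequence is used instead. From 26, the lithium enolate of methyl 3-(dimethylamino)propanoate (LiN(iPr)2, THF, −78 °C) gives the β-hydroxy α-(dimethylaminomethyl) ester F3. MeI converts it into the trimethylammonium iodide F4, and DBU eliminates the amine to unveil the acrylate, returning to 28.

Further compounds
F1 | step 6 | (1S,2R,6R)-enantiomer of adduct 13 | O=C[C@]1(CC=C)[C@H](COCc2ccc(OC)cc2)C=C(O[Si](C)(C)C(C)(C)C)C[C@H]1C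
F2 | step 17 | trimethylsilyl ether of the cis-hydroxy ester 32 | C=C(C(=O)OC)[C@H]1C[C@]2(C[C@H]1O[Si](C)(C)C)C(COCc4ccc(OC)cc4)=C[C@@H]3O[Si](C(C)C)(C(C)C)O[Si](C(C)C)(C(C)C)O[C@H]3[C@@H]2C
F3 | step 14 | 5α-[3-(dimethylaminomethyl)-2-hydroxy-3-(methoxycarbonyl)propyl] compound (diastereomer mixture), otherwise as 26 | COC(OC)C[C@@]1(CC(O)C(CN(C)C)C(=O)OC)C(COCc3ccc(OC)cc3)=C[C@@H]2O[Si](C(C)C)(C(C)C)O[Si](C(C)C)(C(C)C)O[C@H]2[C@@H]1C
F4 | step 14 | trimethylammonium iodide derived from F3 | COC(OC)C[C@@]1(CC(O)C(C[N+](C)(C)C)C(=O)OC)C(COCc3ccc(OC)cc3)=C[C@@H]2O[Si](C(C)C)(C(C)C)O[Si](C(C)C)(C(C)C)O[C@H]2[C@@H]1C.[I-]
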